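# Sideroxylonal B: furan–ynoate Diels–Alder route to ring A and the pyran ring

## The problem

Sideroxylonal B (30) is a (2R,3S,4S)-2-aryl-3-isopropyl-4-isobutylchroman in which ring A (C4a to C8a) and ring B (on C2) are both fully substituted 3,5-diformylphloroglucinol units, and O1 of the pyran ring is one of the ring A oxygens. The three contiguous stereocentres are 2,3-cis (aryl and isopropyl) and 3,4-trans (isopropyl and isobutyl). None of them can be corrected by enolisation once the chroman exists, so they must be set in an open chain and carried through a ring closure that does not touch them. C4 can be set on its own by a catalyst, and C3 and C2 can then be set together by an auxiliary-controlled aldol reaction that overrides C4. C2 is a benzylic ether carbon ortho and para to three oxygens of ring B and would ionise under a Lewis acid if the aryl group were a bare 2,4,6-trimethoxyphenyl, so ring B has to carry its two acceptor carbons whenever acid is used. Four formyl groups chelated to phenols and five free phenols do not tolerate organometallic reagents, strong base or oxidants, so the aldehydes travel masked or at another oxidation level and the phenols are freed last. The key step rests on the pattern of ring A: oxygen on C5, C7 and C8a, carbon on C4a, C6 and C8. C4a–C5–C6–C7 with the C7 oxygen is a 2-alkyl-3-methoxyfuran, C8a (bearing O1) and C8 (bearing carbon) are an alkoxypropiolate, and the four-atom tether C4–C3–C2–O1 joins the two.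

## Retrosynthesis

**30 from 29.** The five O–CH3 bonds are cut last. Every methoxy group of 29 sits ortho to a formyl group, so a boron halide can remove all five by chelation, and ring B then carries two acceptors that keep C2–O1 safe. Methyl is the one phenol protection that passes through every earlier step. The forward reaction only has to spare the benzylic ether.

**29 from 25 (through 28, 27 and 26).** The C6–CHO bond is cut: C6 is the only free aromatic position of 28 and lies between two methoxy groups, so a single Rieche formylation suffices. The C8 aldehyde is traced through alcohol 27 to the ester of 26, which comes from 25 by O-methylation. The C8 carbon is therefore supplied by the alkyne and not by a second, hindered formylation of ring A. The two ring B aldehydes pass through the same reduction and oxidation and need no handling of their own.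

**25 from 22 (key disconnection).** C4a–C8a and C7–C8 are cut, and the C7 phenol oxygen is reconnected to C4a as a furan oxygen. This opens ring A and the pyran ring at once and leaves the open chain 22 with a 3-methoxyfuran, an alkoxypropiolate and all three stereocentres. Against cutting O1–C8a or C2–C3 alone, this cut removes the need to build a hexasubstituted benzene before the stereocentres, and the furan that replaces it is nucleophilic enough to enter by asymmetric catalysis. The forward reaction must be an intramolecular [4+2] cycloaddition to oxanorbornadiene 23, followed by opening of the oxygen bridge at C4a–O with loss of the C7 hydrogen to give phenol 24. The C5 methoxy group and O1 sit on nodal carbons of the C4a/C6/C8 cation and do not help this opening. They favour ionisation at C7–O instead, which is reversible and leads nowhere because C4a has no hydrogen to lose. Ring B is carried as its 3,5-bis(dioxolanyl) trimethyl ether so that C2–O1 does not ionise first, and hydrolysis in the work-up gives 25.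

**22 from 17 and 18.** The O1–C(sp) bond and the alkyne–ester bond are cut. Alcohol 17 and trichloroethene 18 give dichlorovinyl ether 19; elimination to 20 and chlorine–lithium exchange give lithium alkynyl ether 21, which is C-acylated. The C2–O bond of 17 is never broken, so C2 keeps its configuration.

**17 from 14 (through 15 and 16).** The isopropyl group is traced to the acetyl group of ketone 14 by methylenation to 15 and hydrogenation to 16. On the acyclic imide the isopropyl group cannot come from enolate alkylation, since a secondary halide is too poor an electrophile for an imide enolate and the enolate carbon has to receive the aldehyde. A carbonyl carbon at this position is what allows the aldol construction of C2–C3.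

**14 from 9 and 11 (through 12 and 13).** The C2–C3 bond is cut as an anti-aldol between acyl oxazolidinone 9 and aldehyde 11. With the carbonyl carbon destined to become the isopropyl CH, the cis relation of aryl and isopropyl in the ring translates into an anti relation of C2–O and C3–C4 in aldol 12. Auxiliary 7 is chosen to give (S) at the alpha carbon and (R) at the carbinol. The adduct is trapped as a silyl ether because the aldehyde is hindered and the aldolate would revert. The auxiliary is then exchanged for a thioester (13) and a methyl group (14).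

**11 from 10.** Two of the three equivalent formyl groups of trialdehyde 10 are masked as dioxolanes. Ring B thereby has all its carbons from the start, two late formylations are saved, and the ring is weakened as a cation-stabilising group.

**9 from 2 and 4 (through 5, 6 and 8).** The C4–furan bond is cut. 3-Methoxyfuran 2 adds through its C2 to the iminium ion of enal 4 and sets C4 in aldehyde 5. Oxidation to acid 6 and acylation of 7 through mixed anhydride 8 give 9. Enal 4 comes from 3-methylbutanal 3 by a two-carbon Wittig homologation, and 2 from 3-bromofuran 1.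

## Roads not taken

**Alternative 1: intramolecular SNAr.** The cut is O1–C8a. The C2 alkoxide of the open-chain fluoro tetra-aldehyde A2 would displace fluoride, activated by ortho and para formyl groups, and give the pentamethyl ether A1, which is identical with 29.

- Merits: the ring closure is well precedented, cannot disturb the stereocentres, and ends one step from the target with all formyl groups in place. In precedent and in length of the endgame this road is better than the chosen one.
- Weak points: A2 needs a hexasubstituted, electron-poor ring A on C4. Such a ring cannot enter as a nucleophile in a catalytic Friedel–Crafts step, so C4 would require a hindered arylmetal addition. In A2 four free formyl groups would have to coexist with a secondary alkoxide (hemiacetal formation, hydride transfer), and masking them removes the activation that the displacement needs.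
- What the chosen plan sets against it: C4 is set catalytically on a simple furan, and ring A and the pyran ring form in a single step. The price is a ring-forming step without direct precedent.

**Alternative 2: cyclobutenone benzannulation for ring B.** The cut removes three bonds of ring B. 3-Ethoxycyclobut-2-en-1-one A4 would undergo thermal four-electron ring opening and add [2+2] to the C2 siloxyalkyne A5; a second ring opening and six-electron closure would then give the flavan A3.

- Merits: the benzannulation is known for siloxyalkynes and is regiospecific. The electron-rich ring B is absent during all earlier chemistry, so C2 cannot ionise before the last stage. In this respect it is safer than the chosen plan, which answers with the acetal-substituted ring B.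
- Weak points: it builds the easier ring. Ring A, the pyran ring and all three stereocentres must already be present in A5 and need a solution of their own. The siloxyalkyne of A5 can only come from homologation of an ester carbon on C2, and a C2 centre alpha to a carbonyl group is epimerisable. A3 carries three different oxygen substituents and no formyl group, so four formylations and three kinds of deprotection remain.
- Comparison: it complements rather than replaces a ring A strategy. Since ring B is available as the commercial aldehyde 10, building it from A4 costs more steps than it saves.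

**Alternative 3: aryl-oxocarbenium Prins cyclisation.** The cut is C2–C3. A Lewis acid would ionise the alpha-acetoxy ether A7, C3 of the trisubstituted alkene would attack C2, and proton loss would give the 3-isopropenyl chroman A6.

- Merits: it is short. C4 can come from a catalytic phenol alkylation, the cyclisation type is known for alpha-acetoxy ethers, and two stereocentres form in the ring-closing step. In step count it beats the chosen plan.
- Weak points: a chair-like transition state should place the C2 aryl group and the C3 cationic substituent both equatorial, that is 2,3-trans, whereas the target is 2,3-cis. The closure passes through ionisation at the 2,4,6-trimethoxybenzylic carbon, the very event the chosen plan avoids. Hydrogenation of A6, four formylations on an acid-labile flavan and demethylation would still follow.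
- What the chosen plan sets against it: C2 and C3 are fixed in the open chain by an auxiliary-controlled aldol, and ring B reaches the acidic steps already deactivated.

Key step: step 14

## Route

Assumption: 2,4,6-trimethoxybenzene-1,3,5-tricarbaldehyde (10) is taken as a purchasable framework-linker aldehyde; ring B is carried as its bis-dioxolane because a bare 2,4,6-trimethoxybenzylic C2–O bond would not survive the Lewis acid of the key step.

Step 1
Reactants: 1 3-bromofuran
Product: 2 3-methoxyfuran
Conditions: NaOMe, CuBr (10 mol%), MeOH–DMF, 110 °C (sealed); distillation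
Reagents that add atoms: sodium methoxide, [Na+].[O-]C
Why: Copper-catalysed Ullmann-type methoxylation of a heteroaryl bromide; the volatile product is isolated by distillation.

Step 2
Reactants: 3 3-methylbutanal
Product: 4 (E)-5-methylhex-2-enal
Conditions: Ph3P=CHCHO, toluene, 80 °C
Reagents that add atoms: (triphenylphosphoranylidene)acetaldehyde, O=CC=P(c1ccccc1)(c1ccccc1)c1ccccc1
Why: Wittig reaction with the stabilised formylmethylene ylide gives the (E)-enal; slow addition of the ylide limits a second homologation.

Step 3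
Reactants: 2 3-methoxyfuran; 4 (E)-5-methylhex-2-enal
Product: 5 (3S)-3-(3-methoxyfuran-2-yl)-5-methylhexanal
Conditions: (2R,5R)-5-benzyl-2-tert-butyl-3-methylimidazolidin-4-one·CF3CO2H (20 mol%), CH2Cl2–i-PrOH, −40 °C
Reagents that add atoms: none
Why: Iminium-catalysed Friedel–Crafts alkylation of an electron-rich furan; C2 of 2 (ortho to methoxy, alpha to oxygen) is the most nucleophilic carbon, and the (2R,5R) catalyst leaves the Si face of C3 of the (E)-iminium ion open, which sets the (S) centre that becomes C4.

Step 4
Reactants: 5 (3S)-3-(3-methoxyfuran-2-yl)-5-methylhexanal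
Product: 6 (3S)-3-(3-methoxyfuran-2-yl)-5-methylhexanoic acid
Conditions: AgNO3, NaOH, EtOH–H2O, 0 → 23 °C; citric acid to pH 4
Reagents that add atoms: sodium hydroxide, [Na+].[OH-]
Why: Ag2O oxidation of an aldehyde to the acid; chosen over chlorite oxidants, which would attack the methoxyfuran, and the beta stereocentre cannot epimerise.

Step 5
Reactants: 6 (3S)-3-(3-methoxyfuran-2-yl)-5-methylhexanoic acid; 7 (4R)-4-benzyl-1,3-oxazolidin-2-one
Product: 9 (4R)-4-benzyl-3-[(3S)-3-(3-methoxyfuran-2-yl)-5-methylhexanoyl]-1,3-oxazolidin-2-one, via mixed pivalic anhydride 8 (not isolated)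
Conditions: t-BuCOCl, Et3N, THF, −20 °C; then 7, LiCl, 23 °C
Reagents that add atoms: pivaloyl chloride, CC(C)(C)C(=O)Cl (its acyl group stays only in intermediate 8)
Why: N-acylation of the oxazolidinone through a mixed anhydride under LiCl/Et3N; no strong base comes near the furan.

Step 6
Reactants: 10 2,4,6-trimethoxybenzene-1,3,5-tricarbaldehyde
Product: 11 3,5-bis(1,3-dioxolan-2-yl)-2,4,6-trimethoxybenzaldehyde
Conditions: HOCH2CH2OH (2.0 equiv), TsOH (cat.), benzene, reflux with azeotropic removal of water; chromatography, mono- and tris-acetal recycled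
Reagents that add atoms: ethane-1,2-diol, OCCO
Why: Acid-catalysed acetalisation of a threefold symmetric trialdehyde gives the bis-acetal statistically; the other acetals are re-equilibrated under the same conditions.

Step 7
Reactants: 9 (4R)-4-benzyl-3-[(3S)-3-(3-methoxyfuran-2-yl)-5-methylhexanoyl]-1,3-oxazolidin-2-one; 11 3,5-bis(1,3-dioxolan-2-yl)-2,4,6-trimethoxybenzaldehyde
Product: 12 (4R)-4-benzyl-3-[(2S,3S)-2-{(R)-[3,5-bis(1,3-dioxolan-2-yl)-2,4,6-trimethoxyphenyl][(trimethylsilyl)oxy]methyl}-3-(3-methoxyfuran-2-yl)-5-methylhexanoyl]-1,3-oxazolidin-2-one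
Conditions: MgCl2 (20 mol%), Et3N, Me3SiCl, EtOAc, 23 °C
Reagents that add atoms: chlorotrimethylsilane, C[Si](C)(C)Cl
Why: MgCl2-catalysed anti-aldol reaction of an N-acyloxazolidinone with a non-enolisable aromatic aldehyde; the chelated Z-enolate is attacked in a boat transition state on the face opposite the benzyl group, which gives the anti pair with (S) at the future C3 and (R) at the future C2. O-silylation drives the reversible addition to the hindered aldehyde forward.

Step 8
Reactants: 12 silylated aldol imide
Product: 13 S-ethyl (2S,3S)-2-{(R)-[3,5-bis(1,3-dioxolan-2-yl)-2,4,6-trimethoxyphenyl][(trimethylsilyl)oxy]methyl}-3-(3-methoxyfuran-2-yl)-5-methylhexanethioate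
Conditions: EtSH, n-BuLi, THF, 0 °C; H2O
Reagents that add atoms: ethanethiol (as its lithium salt), CCS
Why: Thiolate cleavage of a hindered imide at the exocyclic carbonyl (transthioesterification); the silyl ether stays and the auxiliary is released.

Step 9
Reactants: 13 S-ethyl thioester
Product: 14 (3S,4S)-3-{(R)-[3,5-bis(1,3-dioxolan-2-yl)-2,4,6-trimethoxyphenyl][(trimethylsilyl)oxy]methyl}-4-(3-methoxyfuran-2-yl)-6-methylheptan-2-one
Conditions: Me2CuLi (from CuI, MeLi), Et2O, −78 → −40 °C; aq. NH4Cl
Reagents that add atoms: lithium dimethylcuprate, [Li+].C[Cu-]C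
Why: Cuprate acylation of a thioester stops at the ketone; the non-basic reagent keeps the alpha stereocentre and the beta-silyloxy group.

Step 10
Reactants: 14 methyl ketone
Product: 15 {[(1R,2R,3S)-1-[3,5-bis(1,3-dioxolan-2-yl)-2,4,6-trimethoxyphenyl]-3-(3-methoxyfuran-2-yl)-5-methyl-2-(prop-1-en-2-yl)hexyl]oxy}(trimethyl)silane
Conditions: Cp2TiMe2, toluene, 65 °C, dark
Reagents that add atoms: dimethyltitanocene, [CH3-].[CH3-].[Ti+4].c1cc[cH-]c1.c1cc[cH-]c1
Why: Titanium-alkylidene methylenation of a hindered, enolisable ketone; it avoids the basicity of a phosphorus ylide, which could epimerise C3 or eliminate the beta-silyloxy group.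

Step 11
Reactants: 15 isopropenyl silyl ether
Product: 17 (1R,2S,3S)-1-[3,5-bis(1,3-dioxolan-2-yl)-2,4,6-trimethoxyphenyl]-3-(3-methoxyfuran-2-yl)-5-methyl-2-(propan-2-yl)hexan-1-ol, via isopropyl silyl ether 16 (not isolated)
Conditions: H2 (4 bar), RhCl(PPh3)3 (10 mol%), benzene–EtOH, 40 °C; then K2CO3, MeOH, 0 °C
Reagents that add atoms: none
Why: Homogeneous hydrogenation of the 1,1-disubstituted alkene leaves furan, arene and the benzylic C–O bond alone and creates no stereocentre; methanolysis then removes the trimethylsilyl group.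

Step 12
Reactants: 17 (1R,2S,3S)-1-[3,5-bis(1,3-dioxolan-2-yl)-2,4,6-trimethoxyphenyl]-3-(3-methoxyfuran-2-yl)-5-methyl-2-(propan-2-yl)hexan-1-ol; 18 trichloroethene
Product: 19 (E)-1,2-dichloroethenyl (1R,2S,3S)-1-[3,5-bis(1,3-dioxolan-2-yl)-2,4,6-trimethoxyphenyl]-3-(3-methoxyfuran-2-yl)-5-methyl-2-(propan-2-yl)hexyl ether
Conditions: KH, THF, 0 → 23 °C
Reagents that add atoms: none
Why: The potassium alkoxide adds anti to dichloroacetylene formed in situ from 18; the C2–O bond of the alcohol is not touched, so C2 is retained.

Step 13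
Reactants: 19 (E)-1,2-dichloroethenyl ether
Product: 22 methyl 3-{[(1R,2S,3S)-1-[3,5-bis(1,3-dioxolan-2-yl)-2,4,6-trimethoxyphenyl]-3-(3-methoxyfuran-2-yl)-5-methyl-2-(propan-2-yl)hexyl]oxy}prop-2-ynoate, via chloroethynyl ether 20 (not isolated), via lithium alkynyl ether 21 (not isolated)
Conditions: n-BuLi (2.4 equiv), THF, −78 → −40 °C; ClCO2Me, −78 °C
Reagents that add atoms: butyllithium, [Li]CCCC (lithium stays only in intermediate 21); methyl chloroformate, COC(=O)Cl
Why: Elimination and chlorine–lithium exchange give the lithium alkynyl ether, which is C-acylated by the chloroformate; acetals, methyl ethers and the furan are inert at this temperature.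

Step 14
Reactants: 22 methyl 3-{[(1R,2S,3S)-1-[3,5-bis(1,3-dioxolan-2-yl)-2,4,6-trimethoxyphenyl]-3-(3-methoxyfuran-2-yl)-5-methyl-2-(propan-2-yl)hexyl]oxy}prop-2-ynoate
Product: 25 methyl (2R,3S,4S)-2-(3,5-diformyl-2,4,6-trimethoxyphenyl)-7-hydroxy-5-methoxy-4-(2-methylpropyl)-3-(propan-2-yl)-3,4-dihydro-2H-chromene-8-carboxylate, via oxanorbornadiene cycloadduct 23 (not isolated), via bis-dioxolane phenol 24 (not isolated)
Conditions: Me2AlCl (3 equiv), CH2Cl2, −78 → 0 °C; then 1 M HCl, THF, 23 °C
Reagents that add atoms: water, O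
Why: Proposed new method: Me2AlCl bound to the ester lowers the LUMO of the alkoxypropiolate, the nucleophilic C2 of the 3-methoxyfuran (future C4a) attacks the alkoxy-bearing alkyne carbon (C8a) and the allenolate carbon so formed (C8) closes on furan C5 (C7), a strongly asynchronous normal-demand intramolecular [4+2] cycloaddition whose regiochemistry is fixed by the four-atom tether C4–C3–C2–O1. The closest known reaction type is the intramolecular furan–alkyne Diels–Alder reaction of 2-tethered furans with ynones and ynoates followed by acid opening of the 7-oxanorbornadiene to an annulated phenol, as in the conversion of furan–acetylenedicarboxylate adducts into 3-hydroxyphthalates. The pyran ring closes through the C4a–C8a bond as the six-membered tether ring of the fused cycloadduct 23; ring A closes through C4a–C8a plus C7–C8 and becomes aromatic when the oxygen bridge opens. For the phenol to appear on C7 the bridge must ionise at C4a–O; the C5 methoxy group and O1 lie on nodal carbons of the C4a/C6/C8 cation and do not stabilise it, and they favour ionisation at C7–O instead, but that path is reversible and unproductive because C4a has no hydrogen, so the material should drain through the slower C4a–O ionisation and irreversible loss of the C7 proton. No lasting stereocentre is formed (both bridgeheads become sp2) and C2, C3 and C4 are spectators. The selectivity needed is against ionisation of the benzylic C2–O1 bond and against retro-ene loss of the ynol ether: the first is secured by ring B, whose dioxolane-flanked methoxy groups are twisted out of conjugation and whose acetal oxygens bind the Lewis acid, the second by working at or below 0 °C with a Lewis acid that also scavenges protons. A dioxolane opened by the Lewis acid without methyl transfer is no loss, because aqueous acid in the work-up hydrolyses both dioxolanes anyway and ring B emerges as the diformyl trimethyl ether.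

Step 15
Reactants: 25 C7 phenol
Product: 26 methyl (2R,3S,4S)-2-(3,5-diformyl-2,4,6-trimethoxyphenyl)-5,7-dimethoxy-4-(2-methylpropyl)-3-(propan-2-yl)-3,4-dihydro-2H-chromene-8-carboxylate
Conditions: MeI, K2CO3, DMF, 40 °C
Reagents that add atoms: iodomethane, CI
Why: Williamson O-methylation of the hydrogen-bonded salicylate phenol; with C7–OH capped, the benzylic alcohol of the next step cannot expel water to a quinone methide.

Step 16
Reactants: 26 ester dialdehyde
Product: 27 [(2R,3S,4S)-2-[3,5-bis(hydroxymethyl)-2,4,6-trimethoxyphenyl]-5,7-dimethoxy-4-(2-methylpropyl)-3-(propan-2-yl)-3,4-dihydro-2H-chromen-8-yl]methanol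
Conditions: LiAlH4, THF, 0 → 23 °C; H2O, aq. NaOH
Reagents that add atoms: none
Why: Hydride reduction of the hindered aryl ester together with both aldehydes brings the three carbons to one oxidation level; aryl ethers and the chroman are inert.

Step 17
Reactants: 27 triol
Product: 28 (2R,3S,4S)-2-(3,5-diformyl-2,4,6-trimethoxyphenyl)-5,7-dimethoxy-4-(2-methylpropyl)-3-(propan-2-yl)-3,4-dihydro-2H-chromene-8-carbaldehyde
Conditions: MnO2 (excess), CH2Cl2, 23 °C
Reagents that add atoms: none
Why: MnO2 oxidises electron-rich benzylic alcohols to aldehydes without over-oxidation and under neutral conditions that spare the acid-sensitive benzylic alcohols.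

Step 18
Reactants: 28 trialdehyde
Product: 29 (2R,3S,4S)-2-(3,5-diformyl-2,4,6-trimethoxyphenyl)-5,7-dimethoxy-4-(2-methylpropyl)-3-(propan-2-yl)-3,4-dihydro-2H-chromene-6,8-dicarbaldehyde
Conditions: Cl2CHOMe, TiCl4, CH2Cl2, −20 → 0 °C; aq. HCl
Reagents that add atoms: dichloromethyl methyl ether, COC(Cl)Cl; water, O
Why: Rieche formylation; C6 is the only unsubstituted aromatic carbon and lies between two methoxy groups, and the fully substituted, deactivated ring B keeps C2–O1 intact under TiCl4.

Step 19
Reactants: 29 pentamethyl ether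
Product: 30 sideroxylonal B, (2R,3S,4S)-2-(3,5-diformyl-2,4,6-trihydroxyphenyl)-5,7-dihydroxy-4-(2-methylpropyl)-3-(propan-2-yl)-3,4-dihydro-2H-chromene-6,8-dicarbaldehyde
Conditions: BBr3 (12 equiv), CH2Cl2, −78 → 0 °C; H2O
Reagents that add atoms: none
Why: Boron tribromide cleavage of aryl methyl ethers, helped by chelation to the ortho formyl group that each of the five ethers has; the two acceptors on ring B protect the C2–O1 bond.

## Compound list

1 | 3-bromofuran | Brc1ccoc1 | starting material
2 | 3-methoxyfuran | COc1ccoc1 | intermediate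
3 | 3-methylbutanal | CC(C)CC=O | starting material
4 | (E)-5-methylhex-2-enal | CC(C)C/C=C/C=O | intermediate
5 | (3S)-3-(3-methoxyfuran-2-yl)-5-methylhexanal | CC(C)C[C@H](c1occc1OC)CC=O | intermediate
6 | (3S)-3-(3-methoxyfuran-2-yl)-5-methylhexanoic acid | CC(C)C[C@H](c1occc1OC)CC(=O)O | intermediate
7 | (4R)-4-benzyl-1,3-oxazolidin-2-one | O=C1N[C@H](Cc2ccccc2)CO1 | starting material
8 | mixed anhydride of 6 with pivalic acid | CC(C)C[C@H](c1occc1OC)CC(=O)OC(=O)C(C)(C)C | intermediate
9 | (4R)-4-benzyl-3-[(3S)-3-(3-methoxyfuran-2-yl)-5-methylhexanoyl]-1,3-oxazolidin-2-one | CC(C)C[C@H](c1occc1OC)CC(=O)N1[C@H](Cc2ccccc2)COC1=O | intermediate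
10 | 2,4,6-trimethoxybenzene-1,3,5-tricarbaldehyde | O=Cc1c(OC)c(C=O)c(OC)c(C=O)c1OC | starting material
11 | 3,5-bis(1,3-dioxolan-2-yl)-2,4,6-trimethoxybenzaldehyde | O=Cc1c(OC)c(C2OCCO2)c(OC)c(C2OCCO2)c1OC | intermediate
12 | (4R)-4-benzyl-3-[(2S,3S)-2-{(R)-[3,5-bis(1,3-dioxolan-2-yl)-2,4,6-trimethoxyphenyl][(trimethylsilyl)oxy]methyl}-3-(3-methoxyfuran-2-yl)-5-methylhexanoyl]-1,3-oxazolidin-2-one | CC(C)C[C@H](c1occc1OC)[C@@H]([C@@H](O[Si](C)(C)C)c1c(OC)c(C2OCCO2)c(OC)c(C2OCCO2)c1OC)C(=O)N1[C@H](Cc2ccccc2)COC1=O | intermediate
13 | S-ethyl (2S,3S)-2-{(R)-[3,5-bis(1,3-dioxolan-2-yl)-2,4,6-trimethoxyphenyl][(trimethylsilyl)oxy]methyl}-3-(3-methoxyfuran-2-yl)-5-methylhexanethioate | CC(C)C[C@H](c1occc1OC)[C@@H]([C@@H](O[Si](C)(C)C)c1c(OC)c(C2OCCO2)c(OC)c(C2OCCO2)c1OC)C(=O)SCC | intermediate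
14 | (3S,4S)-3-{(R)-[3,5-bis(1,3-dioxolan-2-yl)-2,4,6-trimethoxyphenyl][(trimethylsilyl)oxy]methyl}-4-(3-methoxyfuran-2-yl)-6-methylheptan-2-one | CC(C)C[C@H](c1occc1OC)[C@@H]([C@@H](O[Si](C)(C)C)c1c(OC)c(C2OCCO2)c(OC)c(C2OCCO2)c1OC)C(C)=O | intermediate
15 | {[(1R,2R,3S)-1-[3,5-bis(1,3-dioxolan-2-yl)-2,4,6-trimethoxyphenyl]-3-(3-methoxyfuran-2-yl)-5-methyl-2-(prop-1-en-2-yl)hexyl]oxy}(trimethyl)silane | CC(C)C[C@H](c1occc1OC)[C@@H]([C@@H](O[Si](C)(C)C)c1c(OC)c(C2OCCO2)c(OC)c(C2OCCO2)c1OC)C(C)=C | intermediate
16 | {[(1R,2S,3S)-1-[3,5-bis(1,3-dioxolan-2-yl)-2,4,6-trimethoxyphenyl]-3-(3-methoxyfuran-2-yl)-5-methyl-2-(propan-2-yl)hexyl]oxy}(trimethyl)silane | CC(C)C[C@H](c1occc1OC)[C@@H]([C@@H](O[Si](C)(C)C)c1c(OC)c(C2OCCO2)c(OC)c(C2OCCO2)c1OC)C(C)C | intermediate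
17 | (1R,2S,3S)-1-[3,5-bis(1,3-dioxolan-2-yl)-2,4,6-trimethoxyphenyl]-3-(3-methoxyfuran-2-yl)-5-methyl-2-(propan-2-yl)hexan-1-ol | CC(C)C[C@H](c1occc1OC)[C@@H]([C@@H](O)c1c(OC)c(C2OCCO2)c(OC)c(C2OCCO2)c1OC)C(C)C | intermediate
18 | trichloroethene | ClC=C(Cl)Cl | starting material
19 | (E)-1,2-dichloroethenyl (1R,2S,3S)-1-[3,5-bis(1,3-dioxolan-2-yl)-2,4,6-trimethoxyphenyl]-3-(3-methoxyfuran-2-yl)-5-methyl-2-(propan-2-yl)hexyl ether | CC(C)C[C@H](c1occc1OC)[C@@H]([C@@H](O/C(Cl)=C\Cl)c1c(OC)c(C2OCCO2)c(OC)c(C2OCCO2)c1OC)C(C)C | intermediate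
20 | chloroethynyl (1R,2S,3S)-1-[3,5-bis(1,3-dioxolan-2-yl)-2,4,6-trimethoxyphenyl]-3-(3-methoxyfuran-2-yl)-5-methyl-2-(propan-2-yl)hexyl ether | CC(C)C[C@H](c1occc1OC)[C@@H]([C@@H](OC#CCl)c1c(OC)c(C2OCCO2)c(OC)c(C2OCCO2)c1OC)C(C)C | intermediate
21 | lithioethynyl (1R,2S,3S)-1-[3,5-bis(1,3-dioxolan-2-yl)-2,4,6-trimethoxyphenyl]-3-(3-methoxyfuran-2-yl)-5-methyl-2-(propan-2-yl)hexyl ether (lithium alkynyl ether) | CC(C)C[C@H](c1occc1OC)[C@@H]([C@@H](OC#C[Li])c1c(OC)c(C2OCCO2)c(OC)c(C2OCCO2)c1OC)C(C)C | intermediate
22 | methyl 3-{[(1R,2S,3S)-1-[3,5-bis(1,3-dioxolan-2-yl)-2,4,6-trimethoxyphenyl]-3-(3-methoxyfuran-2-yl)-5-methyl-2-(propan-2-yl)hexyl]oxy}prop-2-ynoate | CC(C)C[C@H](c1occc1OC)[C@@H]([C@@H](OC#CC(=O)OC)c1c(OC)c(C2OCCO2)c(OC)c(C2OCCO2)c1OC)C(C)C | intermediate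
23 | methyl (2R,3S,4S)-2-[3,5-bis(1,3-dioxolan-2-yl)-2,4,6-trimethoxyphenyl]-5-methoxy-4-(2-methylpropyl)-3-(propan-2-yl)-3,4-dihydro-2H,7H-4a,7-epoxychromene-8-carboxylate (oxygen bridge C4a–O–C7; either bridge diastereomer, both give the same arene) | CC(C)C[C@H]1[C@H](C(C)C)[C@H](c2c(OC)c(C3OCCO3)c(OC)c(C3OCCO3)c2OC)OC2=C(C(=O)OC)C3OC12C(OC)=C3 | intermediate
24 | methyl (2R,3S,4S)-2-[3,5-bis(1,3-dioxolan-2-yl)-2,4,6-trimethoxyphenyl]-7-hydroxy-5-methoxy-4-(2-methylpropyl)-3-(propan-2-yl)-3,4-dihydro-2H-chromene-8-carboxylate | CC(C)C[C@@H]1c2c(OC)cc(O)c(C(=O)OC)c2O[C@@H](c2c(OC)c(C3OCCO3)c(OC)c(C3OCCO3)c2OC)[C@H]1C(C)C | intermediate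
25 | methyl (2R,3S,4S)-2-(3,5-diformyl-2,4,6-trimethoxyphenyl)-7-hydroxy-5-methoxy-4-(2-methylpropyl)-3-(propan-2-yl)-3,4-dihydro-2H-chromene-8-carboxylate | CC(C)C[C@@H]1c2c(OC)cc(O)c(C(=O)OC)c2O[C@@H](c2c(OC)c(C=O)c(OC)c(C=O)c2OC)[C@H]1C(C)C | intermediate
26 | methyl (2R,3S,4S)-2-(3,5-diformyl-2,4,6-trimethoxyphenyl)-5,7-dimethoxy-4-(2-methylpropyl)-3-(propan-2-yl)-3,4-dihydro-2H-chromene-8-carboxylate | CC(C)C[C@@H]1c2c(OC)cc(OC)c(C(=O)OC)c2O[C@@H](c2c(OC)c(C=O)c(OC)c(C=O)c2OC)[C@H]1C(C)C | intermediate
27 | [(2R,3S,4S)-2-[3,5-bis(hydroxymethyl)-2,4,6-trimethoxyphenyl]-5,7-dimethoxy-4-(2-methylpropyl)-3-(propan-2-yl)-3,4-dihydro-2H-chromen-8-yl]methanol | CC(C)C[C@@H]1c2c(OC)cc(OC)c(CO)c2O[C@@H](c2c(OC)c(CO)c(OC)c(CO)c2OC)[C@H]1C(C)C | intermediate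
28 | (2R,3S,4S)-2-(3,5-diformyl-2,4,6-trimethoxyphenyl)-5,7-dimethoxy-4-(2-methylpropyl)-3-(propan-2-yl)-3,4-dihydro-2H-chromene-8-carbaldehyde | CC(C)C[C@@H]1c2c(OC)cc(OC)c(C=O)c2O[C@@H](c2c(OC)c(C=O)c(OC)c(C=O)c2OC)[C@H]1C(C)C | intermediate
29 | (2R,3S,4S)-2-(3,5-diformyl-2,4,6-trimethoxyphenyl)-5,7-dimethoxy-4-(2-methylpropyl)-3-(propan-2-yl)-3,4-dihydro-2H-chromene-6,8-dicarbaldehyde | CC(C)C[C@@H]1c2c(OC)c(C=O)c(OC)c(C=O)c2O[C@@H](c2c(OC)c(C=O)c(OC)c(C=O)c2OC)[C@H]1C(C)C | intermediate
30 | sideroxylonal B, (2R,3S,4S)-2-(3,5-diformyl-2,4,6-trihydroxyphenyl)-5,7-dihydroxy-4-(2-methylpropyl)-3-(propan-2-yl)-3,4-dihydro-2H-chromene-6,8-dicarbaldehyde | CC(C)C[C@@H]1c2c(O)c(C=O)c(O)c(C=O)c2O[C@@H](c2c(O)c(C=O)c(O)c(C=O)c2O)[C@H]1C(C)C | target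

## Step count and risks

Total step count: 19. Longest linear sequence: 17 steps (1, 3–5, 7–19, from 3-bromofuran); steps 2 and 6 are one-step side branches.

**Step 14 (key step, proposed new method).** What may go wrong: the oxygen bridge may open at C7–O, the electronically easier side, and then be diverted irreversibly by demethylation of the C5 oxocarbenium ion or by a 1,2-alkyl shift to a non-aromatic dienone before the slower C4a–O ionisation occurs. The ynol ether may also undergo retro-ene fragmentation before it cyclises, and a dioxolane ionised by the Lewis acid may take up a methyl group from aluminium instead of waiting for hydrolysis.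

Fallback (known chemistry, leaves the furan out; sets out from enal 4 and returns to the route at 29): enal 4 and commercial 3,5-dimethoxyphenol are joined by an iminium-catalysed Friedel–Crafts alkylation with hemiacetal closure. The catalyst is (R)-2-[diphenyl(trimethylsilyloxy)methyl]pyrrolidine with benzoic acid, the enantiomer that leaves the Si face of C3 of 4 open, and the product is (4S)-5,7-dimethoxy-4-(2-methylpropyl)-3,4-dihydro-2H-chromen-2-ol F1. Oxidation with PhI(OAc)2 and catalytic 2,2,6,6-tetramethylpiperidin-1-oxyl gives the lactone (4S)-5,7-dimethoxy-4-(2-methylpropyl)chroman-2-one F2. Its lithium enolate (LiN(SiMe3)2, THF–DMPU) is alkylated with 2-iodopropane trans to the pseudo-axial C4 substituent and gives (3S,4S)-5,7-dimethoxy-4-(2-methylpropyl)-3-(propan-2-yl)chroman-2-one F3; a lithium lactone enolate in a dipolar medium accepts the secondary iodide that an imide enolate does not. Lithiated 1,3,5-trimethoxybenzene (butyllithium, THF) adds once to F3 and gives the keto phenol (2S,3S)-3-(2-hydroxy-4,6-dimethoxyphenyl)-5-methyl-2-(propan-2-yl)-1-(2,4,6-trimethoxyphenyl)hexan-1-one F4. Ionic hydrogenation (Et3SiH, CF3CO2H) of the cyclic oxocarbenium ion closes the chroman (2R,3S,4S)-5,7-dimethoxy-4-(2-methylpropyl)-3-(propan-2-yl)-2-(2,4,6-trimethoxyphenyl)-3,4-dihydro-2H-chromene F5. The acid-labile C2 centre can equilibrate here and is expected to settle as the 2,3-cis isomer, with the aryl group equatorial and the trans alkyl groups diaxial (C4 axial to avoid the C5 methoxy group). Fourfold Rieche formylation (Cl2CHOMe, TiCl4) then gives 29. This fallback gives up the protection of C2–O1 that the main route has and relies on the same thermodynamic preference if C2 ionises before ring B is formylated.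

**Step 7 (anti-aldol).** What may go wrong: low conversion, because silylation of the enolate may outrun addition to the di-ortho-substituted aldehyde, or erosion of the anti selectivity by mismatched double diastereoselection with the C4 centre.

Fallback (sets out from 9 and returns to the route at 12): 9 is enolised with Bu2BOTf and i-Pr2NEt at −78 °C and combined with aldehyde 11 precomplexed with Et2AlCl. This open-transition-state boron aldol on the chelated enolate face gives the free anti-aldol (4R)-4-benzyl-3-[(2S,3S)-2-{(R)-[3,5-bis(1,3-dioxolan-2-yl)-2,4,6-trimethoxyphenyl](hydroxy)methyl}-3-(3-methoxyfuran-2-yl)-5-methylhexanoyl]-1,3-oxazolidin-2-one F6. Silylation with Me3SiCl and imidazole then gives 12.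

**Step 3 (catalytic Friedel–Crafts alkylation).** What may go wrong: acid-promoted hydrolysis or oligomerisation of the enol-ether-like 3-methoxyfuran under the amine salt, or insufficient facial selectivity.

Fallback (auxiliary control in place of catalyst control; sets out from 3 and returns to the route at 9): Knoevenagel–Doebner condensation of 3 with malonic acid gives (E)-5-methylhex-2-enoic acid F7. Pivaloyl chloride and Et3N convert it into the mixed anhydride (E)-5-methylhex-2-enoic pivalic anhydride F8, which is not isolated and acylates 7 in the presence of LiCl to give (4R)-4-benzyl-3-[(E)-5-methylhex-2-enoyl]-1,3-oxazolidin-2-one F9. Et2AlCl chelates F9 in the s-cis form, and 3-methoxyfuran 2 adds to the beta carbon on the face opposite the benzyl group in a Michael-type Friedel–Crafts alkylation. This gives 9 directly and also saves steps 2, 4 and 5.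

**Step 10 (methylenation).** What may go wrong: no reaction at the hindered carbonyl group, or enolisation with loss of the C3 configuration or of the beta-silyloxy group.

Fallback (sets out from 14 and returns to the route at 15): Me3SiCH2Li with CeCl3 adds to 14 and gives the beta-hydroxysilane (3S,4S)-3-{(R)-[3,5-bis(1,3-dioxolan-2-yl)-2,4,6-trimethoxyphenyl][(trimethylsilyl)oxy]methyl}-4-(3-methoxyfuran-2-yl)-2,6-dimethyl-1-(trimethylsilyl)heptan-2-ol F10 as a mixture at the new carbinol carbon. KH in THF then effects Peterson elimination to 15.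

## Further compounds

F1 | step 14 | (4S)-5,7-dimethoxy-4-(2-methylpropyl)-3,4-dihydro-2H-chromen-2-ol | CC(C)C[C@H]1CC(O)Oc2cc(OC)cc(OC)c12
F2 | step 14 | (4S)-5,7-dimethoxy-4-(2-methylpropyl)chroman-2-one | CC(C)C[C@H]1CC(=O)Oc2cc(OC)cc(OC)c12
F3 | step 14 | (3S,4S)-5,7-dimethoxy-4-(2-methylpropyl)-3-(propan-2-yl)chroman-2-one | CC(C)C[C@@H]1c2c(OC)cc(OC)cc2OC(=O)[C@H]1C(C)C
F4 | step 14 | (2S,3S)-3-(2-hydroxy-4,6-dimethoxyphenyl)-5-methyl-2-(propan-2-yl)-1-(2,4,6-trimethoxyphenyl)hexan-1-one | CC(C)C[C@H](c1c(OC)cc(OC)cc1O)[C@H](C(C)C)C(=O)c1c(OC)cc(OC)cc1OC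
F5 | step 14 | (2R,3S,4S)-5,7-dimethoxy-4-(2-methylpropyl)-3-(propan-2-yl)-2-(2,4,6-trimethoxyphenyl)-3,4-dihydro-2H-chromene | CC(C)C[C@@H]1c2c(OC)cc(OC)cc2O[C@@H](c2c(OC)cc(OC)cc2OC)[C@H]1C(C)C
F6 | step 7 | (4R)-4-benzyl-3-[(2S,3S)-2-{(R)-[3,5-bis(1,3-dioxolan-2-yl)-2,4,6-trimethoxyphenyl](hydroxy)methyl}-3-(3-methoxyfuran-2-yl)-5-methylhexanoyl]-1,3-oxazolidin-2-one | CC(C)C[C@H](c1occc1OC)[C@@H]([C@@H](O)c1c(OC)c(C2OCCO2)c(OC)c(C2OCCO2)c1OC)C(=O)N1[C@H](Cc2ccccc2)COC1=O
F7 | step 3 | (E)-5-methylhex-2-enoic acid | CC(C)C/C=C/C(=O)O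
F8 | step 3 | (E)-5-methylhex-2-enoic pivalic anhydride | CC(C)C/C=C/C(=O)OC(=O)C(C)(C)C
F9 | step 3 | (4R)-4-benzyl-3-[(E)-5-methylhex-2-enoyl]-1,3-oxazolidin-2-one | CC(C)C/C=C/C(=O)N1[C@H](Cc2ccccc2)COC1=O
F10 | step 10 | (3S,4S)-3-{(R)-[3,5-bis(1,3-dioxolan-2-yl)-2,4,6-trimethoxyphenyl][(trimethylsilyl)oxy]methyl}-4-(3-methoxyfuran-2-yl)-2,6-dimethyl-1-(trimethylsilyl)heptan-2-ol as a mixture at C2 | CC(C)C[C@H](c1occc1OC)[C@@H]([C@@H](O[Si](C)(C)C)c1c(OC)c(C2OCCO2)c(OC)c(C2OCCO2)c1OC)C(C)(O)C[Si](C)(C)C
A1 | alternative 1 | pentamethyl ether of sideroxylonal B (identical with 29) | CC(C)C[C@@H]1c2c(OC)c(C=O)c(OC)c(C=O)c2O[C@@H](c2c(OC)c(C=O)c(OC)c(C=O)c2OC)[C@H]1C(C)C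
A2 | alternative 1 | open-chain fluoro tetra-aldehyde, 5-[(1R,2S,3S)-3-(2-fluoro-3,5-diformyl-4,6-dimethoxyphenyl)-1-hydroxy-5-methyl-2-(propan-2-yl)hexyl]-2,4,6-trimethoxybenzene-1,3-dicarbaldehyde | CC(C)C[C@H](c1c(F)c(C=O)c(OC)c(C=O)c1OC)[C@H](C(C)C)[C@@H](O)c1c(OC)c(C=O)c(OC)c(C=O)c1OC
A3 | alternative 2 | flavan with ring B as 2'-hydroxy-4'-ethoxy-6'-triisopropylsiloxy arene | CC(C)C[C@@H]1c2c(OC)cc(OC)cc2O[C@@H](c2c(O)cc(OCC)cc2O[Si](C(C)C)(C(C)C)C(C)C)[C@H]1C(C)C
A4 | alternative 2 | 3-ethoxycyclobut-2-en-1-one | CCOC1=CC(=O)C1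
A5 | alternative 2 | (2R,3S,4S)-5,7-dimethoxy-4-(2-methylpropyl)-3-(propan-2-yl)-2-{[tri(propan-2-yl)silyl]oxyethynyl}-3,4-dihydro-2H-chromene | CC(C)C[C@@H]1c2c(OC)cc(OC)cc2O[C@@H](C#CO[Si](C(C)C)(C(C)C)C(C)C)[C@H]1C(C)C
A6 | alternative 3 | 3-isopropenyl analogue of the deformyl pentamethyl ether | CC(C)C[C@@H]1c2c(OC)cc(OC)cc2O[C@@H](c2c(OC)cc(OC)cc2OC)[C@H]1C(C)=C
A7 | alternative 3 | alpha-acetoxy aryl ether, {3,5-dimethoxy-2-[(4S)-2,6-dimethylhept-2-en-4-yl]phenoxy}(2,4,6-trimethoxyphenyl)methyl acetate (acetal carbon unassigned) | CC(C)C[C@@H](C=C(C)C)c1c(OC)cc(OC)cc1OC(OC(C)=O)c1c(OC)cc(OC)cc1OC
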